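**Plan**

1. Numbering (tricyclo[5.3.1.0^{1,5}]undecane): C1 quaternary bridgehead, C2 CH(CHO), C5 ring-fusion CH, C6 C(CH3)(CH2OH), C7 bridgehead CH, C8(CO2H)=C9, C10 CH(O-acyl), C11 CH2; ring A = C1, C5, C6, C7, C11; ring B = C1, C7, C8, C9, C10, C11; ring C = C1 to C5.
2. The retrosynthesis cuts, in this order: the C10–O ester; the exo bonds H–C5 and C6–CH2OH; C4–C5 (ring C); then C7–C8 together with C1–C10 (ring B). This leaves a 2-silyloxycyclopentadiene (ring A carrying the C2–C4 arm) and a vinyldiazoacetate (C8, C9, C10 and the carboxyl); the acyl chain is cut at its Z double bond.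
3. Enabling feature: in ring B the ester-bearing sp2 carbon C8 sits on bridgehead C7, C8=C9 is in place and C10 sits on bridgehead C1, with C11 and C5–C6 as the two other bridges. This is a bicyclo[3.2.1]octa-2,6-diene-2-carboxylate, the pattern a vinylcarbenoid and a cyclopentadiene give by cyclopropanation (C7–C8) followed by a Cope shift (C1–C10).
4. Forward: ring A is bought as 2-methylcyclopent-2-en-1-one and armed at the future C1; ring B is annulated in the key step; ring C is closed third (C4–C5) by B-alkyl Suzuki coupling; CH2OH, H-5 and O-10 are then put on from the exo faces, and the chain is joined last.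
5. Stereochemistry: C2 from a [Rh(cod)2]PF6/(S)-BINAP conjugate vinylation; C1 and C7 from the chiral dirhodium catalyst of the key step; C6, C5 and C10 from an exo-face ene reaction, a hydroxyl-directed hydrogenation and an SeO2 hydroxylation on the rigid bicycle; the chain alkene from a salt-free Wittig reaction.

Key step: step 7

Remark: in this numbering the given descriptors are 1R,2S,5S,6S,7S,10S; H-5, the C6 CH2OH and O-10 all lie on exo faces (syn to C11), so ring C is joined through the endo bond of C5 (trans A/C ring fusion), and the route is built to deliver exactly this arrangement.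

**Route**

Step 1
Reactants: 1 2-methylcyclopent-2-en-1-one; 2 2,2-dimethoxyacetaldehyde
Product: 6 (5E)-5-(2,2-dimethoxyethylidene)-2-methylcyclopent-2-en-1-one, via lithium dienolate 3 (not isolated), via lithium aldolate 4 (not isolated), via aldol mesylate 5 (not isolated)
Conditions: LiN(iPr)2, THF, −78 °C; 2 (anhydrous), −78 °C; MeSO2Cl, −78 → 0 °C; DBU, 0 → 25 °C
Reagents that add atoms: none
Why: Directed aldol condensation: kinetic deprotonation at C5 gives the cross-conjugated lithium dienolate, its aldol adduct is mesylated in the same flask, and E1cB elimination should give the more stable E-alkylidene; no stereocentre remains.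

Step 2
Reactants: 6 (5E)-5-(2,2-dimethoxyethylidene)-2-methylcyclopent-2-en-1-one
Product: 7 5-[(2S)-1,1-dimethoxybut-3-en-2-yl]-2-methylcyclopent-2-en-1-one (epimers at ring C5)
Conditions: [Rh(cod)2]PF6 (3 mol %), (S)-BINAP (3.3 mol %), CH2=CHBF3K, toluene/H2O, 100 °C
Reagents that add atoms: potassium vinyltrifluoroborate [K+].C=C[B-](F)(F)F
Why: Rhodium-catalysed asymmetric 1,4-addition of an alkenylboron reagent (Hayashi–Miyaura reaction) should occur at the exocyclic β-carbon, the 2-methyl-substituted ring enone being a poor acceptor; the chiral rhodium–bisphosphine complex sets the side-chain methine (the ligand enantiomer used is the one that gives S), and the ring α-carbon forms as an epimer mixture that is erased in step 3.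

Step 3
Reactants: 7 5-[(2S)-1,1-dimethoxybut-3-en-2-yl]-2-methylcyclopent-2-en-1-one
Product: 9 {2-[(2S)-1,1-dimethoxybut-3-en-2-yl]-5-methylcyclopenta-1,4-dien-1-yl}oxy(trimethyl)silane, via lithium dienolate 8 (not isolated)
Conditions: LiN(iPr)2, THF, −78 °C; Me3SiCl, −78 → 0 °C; used at once
Reagents that add atoms: chlorotrimethylsilane C[Si](C)(C)Cl
Why: Kinetic deprotonation at the only α′-hydrogen and O-silylation (silyl dienol ether formation) should give the cross-conjugated 2-silyloxy-1,3-diene as a single double-bond isomer, used immediately to outrun 1,5-hydrogen shifts.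

Step 4
Reactants: 10 tert-butyl 3-oxobutanoate
Product: 11 tert-butyl 2-diazo-3-oxobutanoate
Conditions: 4-acetamidobenzenesulfonyl azide, Et3N, MeCN, 0 → 25 °C
Reagents that add atoms: 4-acetamidobenzenesulfonyl azide CC(=O)Nc1ccc(cc1)S(=O)(=O)N=[N+]=[N-]
Why: Regitz diazo transfer to the doubly activated methylene of a β-keto ester.

Step 5
Reactants: 11 tert-butyl 2-diazo-3-oxobutanoate
Product: 12 tert-butyl 2-diazo-3-hydroxybutanoate (racemic)
Conditions: NaBH4, MeOH, 0 °C
Reagents that add atoms: none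
Why: Chemoselective borohydride reduction of the ketone of a 2-diazo-1,3-dicarbonyl compound, the diazo ester being inert; the carbinol centre is lost in step 6.

Step 6
Reactants: 12 tert-butyl 2-diazo-3-hydroxybutanoate
Product: 13 tert-butyl 2-diazobut-3-enoate
Conditions: POCl3, Et3N, CH2Cl2, 0 °C; kept cold and used at once
Reagents that add atoms: none
Why: Dehydration through the dichlorophosphate (E2 elimination) gives the vinyldiazoacetate, which is used immediately because it slowly closes to a pyrazole.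

Step 7
Reactants: 9 {2-[(2S)-1,1-dimethoxybut-3-en-2-yl]-5-methylcyclopenta-1,4-dien-1-yl}oxy(trimethyl)silane; 13 tert-butyl 2-diazobut-3-enoate
Product: 15 tert-butyl (1S,5R)-5-[(2S)-1,1-dimethoxybut-3-en-2-yl]-7-methyl-6-(trimethylsilyloxy)bicyclo[3.2.1]octa-2,6-diene-2-carboxylate, via divinylcyclopropane 14 (not isolated)
Conditions: Rh2(S-DOSP)4 (1 mol %; DOSP = N-(4-dodecylbenzenesulfonyl)prolinate; the R catalyst if the facial sense has to be inverted), pentane, slow addition of 13, −40 → 25 °C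
Reagents that add atoms: none
Why: Loss of N2 from 13 gives an electrophilic rhodium vinylcarbenoid that cyclopropanates the trisubstituted C4=C5 bond of 9, starting at its unsubstituted carbon C4 (the future C7, so that C7–C8 is made), to give the cis-divinylcyclopropane 14, which undergoes Cope rearrangement through a boat transition state that forms C1–C10, opens the three-membered ring and leaves C8=C9 and the silyl enol ether. The closest known reaction type is the tandem cyclopropanation/Cope rearrangement (formal [4+3] cycloaddition) of vinyldiazoacetates with cyclopentadienes and 2-silyloxydienes under dirhodium tetracarboxylate catalysis. The three-membered ring closes by a concerted, asynchronous [2+1] addition, and ring B (with the seven-membered ring C1–C10–C9–C8–C7–C6–C5 around it) closes by a [3,3]-sigmatropic shift. Both new bonds are made on the same face of the flat diene, so C7 and the quaternary C1 are set together by the face the carbenoid attacks, which the chiral dirhodium prolinate dictates, the side-chain stereocentre being remote and free to rotate. The step needs site-selectivity for this double bond over the tetrasubstituted silyl enol ether bond and the side-chain vinyl group, secured by the steric demand of the donor/acceptor carbenoid and the higher nucleophilicity of the diene terminus, and it needs carbenoid rather than vinylogous reactivity, which the hydrocarbon solvent and carboxylate ligands favour.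

Step 8
Reactants: 15 tert-butyl (1S,5R)-5-[(2S)-1,1-dimethoxybut-3-en-2-yl]-7-methyl-6-(trimethylsilyloxy)bicyclo[3.2.1]octa-2,6-diene-2-carboxylate
Product: 16 tert-butyl (1S,5R)-5-[(2S)-1,1-dimethoxybut-3-en-2-yl]-7-methyl-6-(trifluoromethanesulfonyloxy)bicyclo[3.2.1]octa-2,6-diene-2-carboxylate
Conditions: PhN(SO2CF3)2, CsF, 1,2-dimethoxyethane, 25 °C
Reagents that add atoms: N-phenylbis(trifluoromethanesulfonimide) O=S(=O)(N(c1ccccc1)S(=O)(=O)C(F)(F)F)C(F)(F)F
Why: Fluoride unmasks the enolate regiospecifically (the other α-carbon is the quaternary bridgehead) and the triflimide traps it on oxygen (enolate triflation), so the vinyl triflate keeps its double bond toward the methyl-bearing carbon.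

Step 9
Reactants: 16 tert-butyl (1S,5R)-5-[(2S)-1,1-dimethoxybut-3-en-2-yl]-7-methyl-6-(trifluoromethanesulfonyloxy)bicyclo[3.2.1]octa-2,6-diene-2-carboxylate
Product: 18 tert-butyl (1R,2S,7S)-2-(dimethoxymethyl)-6-methyltricyclo[5.3.1.0^{1,5}]undeca-5,8-diene-8-carboxylate, via alkylborane 17 (not isolated)
Conditions: 9-BBN, THF, 0 → 25 °C; then Pd(dppf)Cl2 (10 mol %), AsPh3, Cs2CO3, DMF/H2O, 50 °C
Reagents that add atoms: none
Why: Anti-Markovnikov hydroboration of the only monosubstituted alkene, then intramolecular B-alkyl Suzuki–Miyaura coupling with the vinyl triflate, should close ring C at C4–C5 as a cyclopentene annulated on the tetrasubstituted C5=C6 bond; no stereocentre is formed.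

Step 10
Reactants: 18 tert-butyl (1R,2S,7S)-2-(dimethoxymethyl)-6-methyltricyclo[5.3.1.0^{1,5}]undeca-5,8-diene-8-carboxylate
Product: 19 tert-butyl (1R,2S,6R,7S)-2-(dimethoxymethyl)-6-(hydroxymethyl)-6-methyltricyclo[5.3.1.0^{1,5}]undeca-4,8-diene-8-carboxylate
Conditions: (CH2O)n, Me2AlCl, CH2Cl2, −78 → 0 °C
Reagents that add atoms: formaldehyde (from paraformaldehyde) C=O
Why: Lewis-acid-promoted carbonyl-ene reaction of formaldehyde: the new C–C bond should form at the less hindered alkene carbon C6 (C5 is flanked by the quaternary C1) from the exo face, anti to the C8–C10 bridge, while an exo hydrogen is taken from C4, so CH2OH ends exo on the new quaternary centre and the double bond moves to C4=C5.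

Step 11
Reactants: 19 tert-butyl (1R,2S,6R,7S)-2-(dimethoxymethyl)-6-(hydroxymethyl)-6-methyltricyclo[5.3.1.0^{1,5}]undeca-4,8-diene-8-carboxylate
Product: 20 tert-butyl (1S,2S,5R,6S,7S)-2-(dimethoxymethyl)-6-(hydroxymethyl)-6-methyltricyclo[5.3.1.0^{1,5}]undec-8-ene-8-carboxylate
Conditions: [Ir(cod)(PCy3)(py)]PF6 (5 mol %), H2 (1 atm), CH2Cl2, 0 → 25 °C
Reagents that add atoms: none
Why: Hydroxyl-directed homogeneous hydrogenation: the homoallylic CH2OH on C6 binds iridium and both hydrogens are delivered syn to the exo face of C4=C5, which sets H-5 exo and hence the endo attachment of ring C in an irreversible, kinetically controlled addition, while the remote, electron-poor C8=C9 bond should react more slowly.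

Step 12
Reactants: 20 tert-butyl (1S,2S,5R,6S,7S)-2-(dimethoxymethyl)-6-(hydroxymethyl)-6-methyltricyclo[5.3.1.0^{1,5}]undec-8-ene-8-carboxylate
Product: 21 tert-butyl (1S,2S,5R,6S,7S)-6-[(tert-butyldimethylsilyloxy)methyl]-2-(dimethoxymethyl)-6-methyltricyclo[5.3.1.0^{1,5}]undec-8-ene-8-carboxylate
Conditions: t-BuMe2SiCl, imidazole, DMF, 25 °C
Reagents that add atoms: tert-butyldimethylsilyl chloride CC(C)(C)[Si](C)(C)Cl
Why: Standard silylation of the primary alcohol, so that only O-10 will be free for the later acylation.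

Step 13
Reactants: 21 tert-butyl (1S,2S,5R,6S,7S)-6-[(tert-butyldimethylsilyloxy)methyl]-2-(dimethoxymethyl)-6-methyltricyclo[5.3.1.0^{1,5}]undec-8-ene-8-carboxylate
Product: 22 tert-butyl (1R,2S,5S,6S,7S,10S)-6-[(tert-butyldimethylsilyloxy)methyl]-2-(dimethoxymethyl)-10-hydroxy-6-methyltricyclo[5.3.1.0^{1,5}]undec-8-ene-8-carboxylate
Conditions: SeO2 (30 mol %), t-BuOOH, CH2Cl2, 25 → 40 °C
Reagents that add atoms: tert-butyl hydroperoxide CC(C)(C)OO (terminal oxidant), selenium dioxide O=[Se]=O (oxygen carrier)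
Why: Allylic hydroxylation by SeO2 (ene reaction then [2,3]-sigmatropic shift; Riley oxidation) can occur only at C10, the other allylic carbon being the bridgehead C7, and oxygen should be delivered to the exo face because the endo face is covered by ring C and the C6 methyl group.

Step 14
Reactants: 23 7-bromoheptan-1-ol
Product: 24 (7-bromoheptyloxy)(tert-butyl)dimethylsilane
Conditions: t-BuMe2SiCl, imidazole, DMF, 25 °C
Reagents that add atoms: tert-butyldimethylsilyl chloride CC(C)(C)[Si](C)(C)Cl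
Why: Routine silyl protection of a primary alcohol.

Step 15
Reactants: 24 (7-bromoheptyloxy)(tert-butyl)dimethylsilane
Product: 25 [7-(tert-butyldimethylsilyloxy)heptyl]triphenylphosphonium bromide
Conditions: PPh3, MeCN, reflux
Reagents that add atoms: triphenylphosphine c1ccc(cc1)P(c1ccccc1)c1ccccc1
Why: SN2 quaternisation of triphenylphosphine by a primary bromide.

Step 16
Reactants: 25 [7-(tert-butyldimethylsilyloxy)heptyl]triphenylphosphonium bromide; 26 methyl 9-oxononanoate
Product: 28 methyl (9Z)-16-(tert-butyldimethylsilyloxy)hexadec-9-enoate, via phosphorus ylide 27 (not isolated)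
Conditions: NaN(SiMe3)2, THF, −78 °C; 26; −78 → 25 °C
Reagents that add atoms: none
Why: Wittig reaction of a non-stabilised ylide under lithium-free conditions, which should give the Z-alkene by kinetic control.

Step 17
Reactants: 28 methyl (9Z)-16-(tert-butyldimethylsilyloxy)hexadec-9-enoate
Product: 29 (9Z)-16-(tert-butyldimethylsilyloxy)hexadec-9-enoic acid
Conditions: LiOH, THF/MeOH/H2O, 25 °C; then 1 M HCl to pH 4
Reagents that add atoms: lithium hydroxide [Li+].[OH-]
Why: Saponification of the methyl ester, which the primary silyl ether and the Z-alkene should survive.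

Step 18
Reactants: 29 (9Z)-16-(tert-butyldimethylsilyloxy)hexadec-9-enoic acid; 22 tert-butyl (1R,2S,5S,6S,7S,10S)-6-[(tert-butyldimethylsilyloxy)methyl]-2-(dimethoxymethyl)-10-hydroxy-6-methyltricyclo[5.3.1.0^{1,5}]undec-8-ene-8-carboxylate
Product: 31 tert-butyl (1R,2S,5S,6S,7S,10S)-10-{[(9Z)-16-(tert-butyldimethylsilyloxy)hexadec-9-enoyl]oxy}-6-[(tert-butyldimethylsilyloxy)methyl]-2-(dimethoxymethyl)-6-methyltricyclo[5.3.1.0^{1,5}]undec-8-ene-8-carboxylate, via mixed anhydride 30 (not isolated)
Conditions: 2,4,6-trichlorobenzoyl chloride, Et3N, THF, 25 °C; then 22, DMAP, toluene, 40 °C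
Reagents that add atoms: none
Why: Yamaguchi esterification through the mixed anhydride and the acylpyridinium ion should acylate the hindered secondary allylic alcohol with retention at C10.

Step 19
Reactants: 31 tert-butyl (1R,2S,5S,6S,7S,10S)-10-{[(9Z)-16-(tert-butyldimethylsilyloxy)hexadec-9-enoyl]oxy}-6-[(tert-butyldimethylsilyloxy)methyl]-2-(dimethoxymethyl)-6-methyltricyclo[5.3.1.0^{1,5}]undec-8-ene-8-carboxylate
Product: 32 (1R,2S,5S,6S,7S,10S)-2-formyl-10-{[(9Z)-16-hydroxyhexadec-9-enoyl]oxy}-6-(hydroxymethyl)-6-methyltricyclo[5.3.1.0^{1,5}]undec-8-ene-8-carboxylic acid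
Conditions: CF3CO2H/CH2Cl2/H2O (10:10:1), 0 → 25 °C; aqueous NaHCO3 work-up
Reagents that add atoms: water O
Why: Acidolysis should remove the tert-butyl ester (as isobutene), both silyl ethers and the dimethyl acetal in one operation, under conditions that the allylic ester, the Z-alkene and the stereocentre next to the aldehyde are expected to survive.

**Compound list**

1 | 2-methylcyclopent-2-en-1-one | CC1=CCCC1=O | starting material
2 | 2,2-dimethoxyacetaldehyde | COC(OC)C=O | starting material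
3 | lithium 5-methylcyclopenta-1,4-dien-1-olate | [Li+].CC1=CCC=C1[O-] | intermediate
4 | lithium 2,2-dimethoxy-1-(3-methyl-2-oxocyclopent-3-en-1-yl)ethan-1-olate (diastereomer mixture) | [Li+].CC1=CCC(C([O-])C(OC)OC)C1=O | intermediate
5 | 2,2-dimethoxy-1-(3-methyl-2-oxocyclopent-3-en-1-yl)ethyl methanesulfonate (diastereomer mixture) | CC1=CCC(C(OS(C)(=O)=O)C(OC)OC)C1=O | intermediate
6 | (5E)-5-(2,2-dimethoxyethylidene)-2-methylcyclopent-2-en-1-one | CC1=CC/C(=C\C(OC)OC)C1=O | intermediate
7 | 5-[(2S)-1,1-dimethoxybut-3-en-2-yl]-2-methylcyclopent-2-en-1-one (epimers at ring C5) | CC1=CCC(C1=O)[C@@H](C(OC)OC)C=C | intermediate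
8 | lithium 2-[(2S)-1,1-dimethoxybut-3-en-2-yl]-5-methylcyclopenta-1,4-dien-1-olate | [Li+].CC1=CCC(=C1[O-])[C@@H](C(OC)OC)C=C | intermediate
9 | {2-[(2S)-1,1-dimethoxybut-3-en-2-yl]-5-methylcyclopenta-1,4-dien-1-yl}oxy(trimethyl)silane | CC1=CCC(=C1O[Si](C)(C)C)[C@@H](C(OC)OC)C=C | intermediate
10 | tert-butyl 3-oxobutanoate | CC(=O)CC(=O)OC(C)(C)C | starting material
11 | tert-butyl 2-diazo-3-oxobutanoate | CC(=O)C(=[N+]=[N-])C(=O)OC(C)(C)C | intermediate
12 | tert-butyl 2-diazo-3-hydroxybutanoate (racemic) | CC(O)C(=[N+]=[N-])C(=O)OC(C)(C)C | intermediate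
13 | tert-butyl 2-diazobut-3-enoate | C=CC(=[N+]=[N-])C(=O)OC(C)(C)C | intermediate
14 | tert-butyl 3-[(2S)-1,1-dimethoxybut-3-en-2-yl]-6-ethenyl-1-methyl-2-(trimethylsilyloxy)bicyclo[3.1.0]hex-2-ene-6-carboxylate (ethenyl cis to the five-membered ring) | C=C[C@@]1(C(=O)OC(C)(C)C)[C@H]2CC(=C(O[Si](C)(C)C)[C@@]12C)[C@@H](C(OC)OC)C=C | intermediate
15 | tert-butyl (1S,5R)-5-[(2S)-1,1-dimethoxybut-3-en-2-yl]-7-methyl-6-(trimethylsilyloxy)bicyclo[3.2.1]octa-2,6-diene-2-carboxylate | CC1=C(O[Si](C)(C)C)[C@@]2(CC=C(C(=O)OC(C)(C)C)[C@H]1C2)[C@@H](C(OC)OC)C=C | intermediate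
16 | tert-butyl (1S,5R)-5-[(2S)-1,1-dimethoxybut-3-en-2-yl]-7-methyl-6-(trifluoromethanesulfonyloxy)bicyclo[3.2.1]octa-2,6-diene-2-carboxylate | CC1=C(OS(=O)(=O)C(F)(F)F)[C@@]2(CC=C(C(=O)OC(C)(C)C)[C@H]1C2)[C@@H](C(OC)OC)C=C | intermediate
17 | tert-butyl (1S,5R)-5-[(2S)-4-(9-borabicyclo[3.3.1]nonan-9-yl)-1,1-dimethoxybutan-2-yl]-7-methyl-6-(trifluoromethanesulfonyloxy)bicyclo[3.2.1]octa-2,6-diene-2-carboxylate | CC1=C(OS(=O)(=O)C(F)(F)F)[C@@]2(CC=C(C(=O)OC(C)(C)C)[C@H]1C2)[C@@H](C(OC)OC)CCB3C4CCCC3CCC4 | intermediate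
18 | tert-butyl (1R,2S,7S)-2-(dimethoxymethyl)-6-methyltricyclo[5.3.1.0^{1,5}]undeca-5,8-diene-8-carboxylate | CC1=C2CC[C@H](C(OC)OC)[C@]23CC=C(C(=O)OC(C)(C)C)[C@H]1C3 | intermediate
19 | tert-butyl (1R,2S,6R,7S)-2-(dimethoxymethyl)-6-(hydroxymethyl)-6-methyltricyclo[5.3.1.0^{1,5}]undeca-4,8-diene-8-carboxylate (CH2OH exo) | C[C@@]1(CO)[C@@H]2C[C@]3(CC=C2C(=O)OC(C)(C)C)[C@@H](C(OC)OC)CC=C13 | intermediate
20 | tert-butyl (1S,2S,5R,6S,7S)-2-(dimethoxymethyl)-6-(hydroxymethyl)-6-methyltricyclo[5.3.1.0^{1,5}]undec-8-ene-8-carboxylate (H-5 exo) | C[C@@]1(CO)[C@@H]2C[C@]3(CC=C2C(=O)OC(C)(C)C)[C@@H](C(OC)OC)CC[C@@H]13 | intermediate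
21 | tert-butyl (1S,2S,5R,6S,7S)-6-[(tert-butyldimethylsilyloxy)methyl]-2-(dimethoxymethyl)-6-methyltricyclo[5.3.1.0^{1,5}]undec-8-ene-8-carboxylate | C[C@@]1(CO[Si](C)(C)C(C)(C)C)[C@@H]2C[C@]3(CC=C2C(=O)OC(C)(C)C)[C@@H](C(OC)OC)CC[C@@H]13 | intermediate
22 | tert-butyl (1R,2S,5S,6S,7S,10S)-6-[(tert-butyldimethylsilyloxy)methyl]-2-(dimethoxymethyl)-10-hydroxy-6-methyltricyclo[5.3.1.0^{1,5}]undec-8-ene-8-carboxylate (OH exo) | C[C@@]1(CO[Si](C)(C)C(C)(C)C)[C@@H]2C[C@]3([C@@H](O)C=C2C(=O)OC(C)(C)C)[C@@H](C(OC)OC)CC[C@@H]13 | intermediate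
23 | 7-bromoheptan-1-ol | OCCCCCCCBr | starting material
24 | (7-bromoheptyloxy)(tert-butyl)dimethylsilane | CC(C)(C)[Si](C)(C)OCCCCCCCBr | intermediate
25 | [7-(tert-butyldimethylsilyloxy)heptyl]triphenylphosphonium bromide | CC(C)(C)[Si](C)(C)OCCCCCCC[P+](c1ccccc1)(c1ccccc1)c1ccccc1.[Br-] | intermediate
26 | methyl 9-oxononanoate | COC(=O)CCCCCCCC=O | starting material
27 | [7-(tert-butyldimethylsilyloxy)heptylidene]triphenylphosphorane | CC(C)(C)[Si](C)(C)OCCCCCCC=P(c1ccccc1)(c1ccccc1)c1ccccc1 | intermediate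
28 | methyl (9Z)-16-(tert-butyldimethylsilyloxy)hexadec-9-enoate | COC(=O)CCCCCCC/C=C\CCCCCCO[Si](C)(C)C(C)(C)C | intermediate
29 | (9Z)-16-(tert-butyldimethylsilyloxy)hexadec-9-enoic acid | OC(=O)CCCCCCC/C=C\CCCCCCO[Si](C)(C)C(C)(C)C | intermediate
30 | (9Z)-16-(tert-butyldimethylsilyloxy)hexadec-9-enoic 2,4,6-trichlorobenzoic anhydride | O=C(OC(=O)c1c(Cl)cc(Cl)cc1Cl)CCCCCCC/C=C\CCCCCCO[Si](C)(C)C(C)(C)C | intermediate
31 | tert-butyl (1R,2S,5S,6S,7S,10S)-10-{[(9Z)-16-(tert-butyldimethylsilyloxy)hexadec-9-enoyl]oxy}-6-[(tert-butyldimethylsilyloxy)methyl]-2-(dimethoxymethyl)-6-methyltricyclo[5.3.1.0^{1,5}]undec-8-ene-8-carboxylate | C[C@@]1(CO[Si](C)(C)C(C)(C)C)[C@@H]2C[C@]3([C@@H](OC(=O)CCCCCCC/C=C\CCCCCCO[Si](C)(C)C(C)(C)C)C=C2C(=O)OC(C)(C)C)[C@@H](C(OC)OC)CC[C@@H]13 | intermediate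
32 | (1R,2S,5S,6S,7S,10S)-2-formyl-10-{[(9Z)-16-hydroxyhexadec-9-enoyl]oxy}-6-(hydroxymethyl)-6-methyltricyclo[5.3.1.0^{1,5}]undec-8-ene-8-carboxylic acid | C[C@@]1(CO)[C@@H]2C[C@]3([C@@H](OC(=O)CCCCCCC/C=C\CCCCCCO)C=C2C(=O)O)[C@@H](C=O)CC[C@@H]13 | target

**Totals and risks**

Total step count: 19. Longest linear sequence: 12 steps (1, 2, 3, 7, 8, 9, 10, 11, 12, 13, 18, 19).

Steps most likely to fail:

1. Step 11. Hydrogen may be delivered to the endo face (giving the unstrained cis ring fusion), or the conjugated C8=C9 bond may be reduced along with C4=C5.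

2. Step 10. The ene reaction may bond at C5 instead of C6 (moving the double bond to an exocyclic methylene), or the Lewis acid may ionise the acetal or the tert-butyl ester. Fallback: the quaternary centre would be made by enolate alkylation and ring C closed on the ketone. Setting out from 15, fluoride (TASF, THF, −78 °C) liberates the enolate, which is alkylated on its exo face with 4-methoxybenzyl chloromethyl ether to give the α-quaternary ketone F1. Hydroboration of the vinyl group (9-BBN; NaBO3) gives the primary alcohol F2, and iodine (I2), PPh3 and imidazole give the iodide F3. SmI2 with HMPA in THF then closes ring C by Barbier addition to the ketone, giving the tertiary alcohol F4. Dehydration with the Burgess reagent gives the C4=C5 alkene F5, and DDQ (CH2Cl2, pH 7 buffer) removes the 4-methoxybenzyl group, which brings the route back at 19.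

3. Step 13. The deactivated allylic position of the enoate may not react with SeO2, or the product may over-oxidise to the ketone. Fallback: radical bromination and solvolysis replace the ene oxidation. Setting out from 21, N-bromosuccinimide with a radical initiator (PhCF3, 80 °C; Wohl–Ziegler bromination) should give the exo C10 bromide F6. Silver trifluoromethanesulfonate (AgOSO2CF3) in aqueous acetone should then replace bromide by hydroxyl from the open exo face, which brings the route back at 22.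

**Further compounds**

F1 | step 10 | tert-butyl 5-[(2S)-1,1-dimethoxybut-3-en-2-yl]-7-[(4-methoxybenzyloxy)methyl]-7-methyl-6-oxobicyclo[3.2.1]oct-2-ene-2-carboxylate (ether arm exo) | C[C@@]1(COCc4ccc(OC)cc4)[C@@H]2C[C@](CC=C2C(=O)OC(C)(C)C)([C@@H](C(OC)OC)C=C)C1=O
F2 | step 10 | tert-butyl 5-[(2S)-4-hydroxy-1,1-dimethoxybutan-2-yl]-7-[(4-methoxybenzyloxy)methyl]-7-methyl-6-oxobicyclo[3.2.1]oct-2-ene-2-carboxylate | C[C@@]1(COCc4ccc(OC)cc4)[C@@H]2C[C@](CC=C2C(=O)OC(C)(C)C)([C@@H](C(OC)OC)CCO)C1=O
F3 | step 10 | tert-butyl 5-[(2S)-4-iodo-1,1-dimethoxybutan-2-yl]-7-[(4-methoxybenzyloxy)methyl]-7-methyl-6-oxobicyclo[3.2.1]oct-2-ene-2-carboxylate | C[C@@]1(COCc4ccc(OC)cc4)[C@@H]2C[C@](CC=C2C(=O)OC(C)(C)C)([C@@H](C(OC)OC)CCI)C1=O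
F4 | step 10 | tert-butyl 2-(dimethoxymethyl)-5-hydroxy-6-[(4-methoxybenzyloxy)methyl]-6-methyltricyclo[5.3.1.0^{1,5}]undec-8-ene-8-carboxylate (C4 exo and OH endo on C5) | C[C@@]1(COCc4ccc(OC)cc4)[C@@H]2C[C@]3(CC=C2C(=O)OC(C)(C)C)[C@@H](C(OC)OC)CC[C@]13O
F5 | step 10 | 4-methoxybenzyl ether of 19 | C[C@@]1(COCc4ccc(OC)cc4)[C@@H]2C[C@]3(CC=C2C(=O)OC(C)(C)C)[C@@H](C(OC)OC)CC=C13
F6 | step 13 | exo C10 bromide of 21 | C[C@@]1(CO[Si](C)(C)C(C)(C)C)[C@@H]2C[C@]3([C@@H](Br)C=C2C(=O)OC(C)(C)C)[C@@H](C(OC)OC)CC[C@@H]13
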